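The carbocycle of the tetrahydrochromone half is cut at C8–C8a. C8a, the oxygen-bearing enol carbon of the pyranone ring, is a ketone in disguise and C8 a carbinol, so the pair is an acyloin, and the all-trans C5–C7 triol is C2–C4 of D-xylose. A triazolium carbene unites the two aldehyde carbons of the one-carbon-homologated xylose dialdehyde 7, closing the six-membered ring and giving, in one operation, the C8a ketone, the only free hydroxyl (O8) and the C8 stereocentre (8). The ketone then carries the pyranone (ynal aldol, oxidation, 6-endo closure), O8 is arylated with retention by a paeonol-derived iodochromone, and the benzyl ethers fall last.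

Key step: step 6

Remark: methyl β-D-xylopyranoside is taken as the commercial, anomerically pure form of D-xylose; which antipode of the chiral triazolium salt reinforces the substrate's own facial preference is assumed to be settled by running both.

Step 1
Reactants: 1 methyl β-D-xylopyranoside
Product: 2 methyl 2,3,4-tri-O-benzyl-β-D-xylopyranoside
Conditions: NaH, BnBr, Bu4NI (cat.), DMF, 0 °C to rt
Reagents that add atoms: benzyl bromide, BrCc1ccccc1
Why: Williamson etherification of the three secondary hydroxyls is routine on methyl pentopyranosides and leaves the acetal and all stereocentres untouched.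

Step 2
Reactants: 2 methyl 2,3,4-tri-O-benzyl-β-D-xylopyranoside
Product: 3 2,3,4-tri-O-benzyl-D-xylopyranose (anomeric mixture)
Conditions: AcOH, 2 M aq. HCl, 85 °C
Reagents that add atoms: water, O
Why: Acid-catalysed glycoside hydrolysis through the oxocarbenium ion frees the hemiacetal while benzyl ethers survive, and the anomeric mixture is immaterial because C1 becomes sp2 in the next step.

Step 3
Reactants: 3 2,3,4-tri-O-benzyl-D-xylopyranose
Product: 4 3,4,5-tri-O-benzyl-1,2-dideoxy-D-xylo-hex-1-enitol
Conditions: Ph3PCH3Br, n-BuLi, THF, −20 °C to rt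
Reagents that add atoms: methyltriphenylphosphonium bromide, C[P+](c1ccccc1)(c1ccccc1)c1ccccc1.[Br-]
Why: Wittig methylenation of the open-chain aldehyde in equilibrium with the lactol, a standard olefination of benzylated aldoses, adds the carbon that becomes C8a and releases the primary hydroxyl on the future C8, the non-stabilised ylide at low temperature keeping epimerisation next to the aldehyde in check.

Step 4
Reactants: 4 3,4,5-tri-O-benzyl-1,2-dideoxy-D-xylo-hex-1-enitol
Product: 6 3,4,5-tri-O-benzyl-2-deoxy-D-xylo-hexitol, via bis-borane adduct 5 (not isolated)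
Conditions: 9-BBN (2.5 equiv), THF, 0 °C to rt; then 3 M aq. NaOH, 30% aq. H2O2, 0 °C to rt
Reagents that add atoms: hydrogen peroxide, OO
Why: Anti-Markovnikov hydroboration–oxidation of the terminal alkene with a bulky dialkylborane places oxygen on the terminal carbon only, giving a stable 1,6-diol in which both future aldehyde carbons sit at the alcohol level.

Step 5
Reactants: 6 3,4,5-tri-O-benzyl-2-deoxy-D-xylo-hexitol
Product: 7 3,4,5-tri-O-benzyl-2-deoxy-D-xylo-hexodialdose
Conditions: (COCl)2, DMSO, CH2Cl2, −78 °C; then i-Pr2NEt, −78 to −30 °C; cold pH 7 buffer; crude 7 used at once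
Reagents that add atoms: none
Why: Double Swern oxidation activates both primary alcohols before base is added, so no hydroxy aldehyde (hence no lactol or lactone) intervenes, and the cold hindered-amine step should deliver the dialdehyde without epimerisation at C7 or loss of benzyl alcohol.

Step 6
Reactants: 7 3,4,5-tri-O-benzyl-2-deoxy-D-xylo-hexodialdose
Product: 8 (2S,3R,4R,5S)-3,4,5-tris(benzyloxy)-2-hydroxycyclohexan-1-one
Conditions: (5aR,10bS)-2-(pentafluorophenyl)-5a,10b-dihydro-4H,6H-indeno[2,1-b][1,2,4]triazolo[4,3-d][1,4]oxazin-2-ium tetrafluoroborate or its enantiomer (15 mol %, matched antipode), i-Pr2NEt (15 mol %), 4 Å MS, CH2Cl2 (0.02 M), Ar, 0 °C to rt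
Reagents that add atoms: none
Why: The carbene adds reversibly to both formyl groups, but the Breslow enaminol should form faster at the unhindered CH2–CHO terminus (C8a), whose acyl-anion carbon then attacks the more electrophilic α-benzyloxy aldehyde (C8), and release of the carbene leaves the ketone at C8a and the only free hydroxyl at C8. The closest known reaction type is the triazolium-catalysed intramolecular crossed benzoin (acyloin) cyclisation of carbohydrate-derived dialdehydes to protected inososes. The cyclohexane ring closes in the 6-exo-trig mode, the C8 carbonyl oxygen staying outside the ring. The new stereocentre C8 is set in a chair-like transition state with the three benzyloxy groups equatorial, the forming bond anti to the C7–O bond (polar Felkin–Anh arrangement) and the aldehyde oxygen axial and hydrogen-bonded to the enaminol hydroxyl, which places O8 cis to O7, and the chiral triazolium is used as the antipode that reinforces this preference. The step needs donor/acceptor chemoselectivity and freedom from base-induced enolisation (five-ring aldol, loss of the C5 benzyloxy group), the first secured by the steric and electronic difference between the two aldehydes and the second by an acidic N-pentafluorophenyl triazolium that needs only a sub-stoichiometric hindered amine.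

Step 7
Reactants: 8 (2S,3R,4R,5S)-3,4,5-tris(benzyloxy)-2-hydroxycyclohexan-1-one
Product: 9 (2S,3S,4R,5S)-3,4,5-tris(benzyloxy)-2-[(triethylsilyl)oxy]cyclohexan-1-one (O-triethylsilyl ether of 8, the change of descriptor at C3 being formal)
Conditions: TESCl, imidazole, CH2Cl2, 0 °C
Reagents that add atoms: chlorotriethylsilane, CC[Si](CC)(CC)Cl
Why: Silylation of the α-ketol hydroxyl under mild imidazole buffering caps O8 before enolate and oxidation chemistry, blocking α-ketol transposition and over-oxidation with a group that survives strong base and periodinane yet leaves in mild acid without touching benzyl ethers.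

Step 8
Reactants: 10 4-phenyl-1-butyne
Product: 12 5-phenylpent-2-ynal, via lithium acetylide 11 (not isolated)
Conditions: n-BuLi, THF, −78 °C; then DMF, −78 to 0 °C; inverse quench into 10% aq. KH2PO4/MTBE
Reagents that add atoms: N,N-dimethylformamide, CN(C)C=O
Why: Formylation of a lithium acetylide with DMF is the standard route to 2-ynals, the buffered inverse quench preventing conjugate addition of the liberated dimethylamine.

Step 9
Reactants: 9 (2S,3S,4R,5S)-3,4,5-tris(benzyloxy)-2-[(triethylsilyl)oxy]cyclohexan-1-one; 12 5-phenylpent-2-ynal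
Product: 14 (2S,3S,4R,5S)-3,4,5-tris(benzyloxy)-6-(1-hydroxy-5-phenylpent-2-yn-1-yl)-2-[(triethylsilyl)oxy]cyclohexan-1-one (mixture of C6/carbinol diastereomers), via lithium enolate 13 (not isolated)
Conditions: LiN(SiMe3)2, THF, −78 °C; then 12, −78 °C; sat. aq. NH4Cl at −78 °C
Reagents that add atoms: none
Why: Kinetic deprotonation should occur at the C6 methylene (future C4a), which has an axial C–H aligned with the carbonyl whereas H2 is equatorial and shielded by the axial silyloxy group, and the lithium enolate adds 1,2 to the ynal in a directed aldol reaction, the equatorial C5–O bond lying near the nodal plane of the enolate so that E1cB loss of benzyl alcohol is slow, and both new stereocentres are erased later.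

Step 10
Reactants: 14 aldol adduct
Product: 15 3,4,5-tris(benzyloxy)-6-(5-phenylpent-2-ynoyl)-2-[(triethylsilyl)oxy]cyclohexan-1-one, enol form (ring stereocentres C2–C5 as in 9)
Conditions: Dess–Martin periodinane, NaHCO3, CH2Cl2, 0 °C to rt
Reagents that add atoms: none
Why: Dess–Martin oxidation of a β-hydroxy ketone that is also a propargylic alcohol gives the alkynyl 1,3-diketone under buffered, non-basic conditions, and enolisation removes the C6 stereocentre.

Step 11
Reactants: 15 enolised alkynyl 1,3-diketone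
Product: 17 (5S,6R,7R,8S)-5,6,7-tris(benzyloxy)-8-hydroxy-2-(2-phenylethyl)-5,6,7,8-tetrahydro-4H-chromen-4-one, via silyl-protected tetrahydrochromenone 16 (not isolated)
Conditions: TsOH·H2O (20 mol %), CH2Cl2, rt; then MeOH, rt
Reagents that add atoms: none
Why: Brønsted acid promotes 6-endo-dig oxa-Michael addition of the C8a enol oxygen to the β-carbon of the ynone, the established acid-mediated closure of enolised alkynyl diketones and ortho-hydroxyaryl ynones to 4-pyranones (the 5-exo mode would be anti-Michael), and added methanol then solvolyses the triethylsilyl ether while the protonated, electron-poor pyranone protects the C5 benzyl ether from ionisation.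

Step 12
Reactants: 18 paeonol (2-hydroxy-4-methoxyacetophenone)
Product: 19 1-(2-hydroxy-5-iodo-4-methoxyphenyl)ethan-1-one
Conditions: NIS, TFA (cat.), MeCN, rt
Reagents that add atoms: N-iodosuccinimide, IN1C(=O)CCC1=O
Why: Electrophilic aromatic iodination should go para to the phenolic hydroxyl and ortho to the methoxy group (C5), the alternative C3 being flanked by two substituents.

Step 13
Reactants: 19 1-(2-hydroxy-5-iodo-4-methoxyphenyl)ethan-1-one; 20 ethyl 3-phenylpropanoate
Product: 22 6-iodo-7-methoxy-2-(2-phenylethyl)-4H-chromen-4-one, via 1,3-diketone 21 (not isolated)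
Conditions: NaH (4 equiv), THF, reflux; aq. HCl; then AcOH, conc. H2SO4 (cat.), 90 °C
Reagents that add atoms: none
Why: Crossed Claisen condensation of the acetophenone enolate with the ester followed by acid-catalysed cyclodehydration onto the ortho-hydroxyl is the standard synthesis of 2-(2-phenylethyl)chromones, and the aryl iodide is inert to both stages.

Step 14
Reactants: 17 (5S,6R,7R,8S)-5,6,7-tris(benzyloxy)-8-hydroxy-2-(2-phenylethyl)-5,6,7,8-tetrahydro-4H-chromen-4-one; 22 6-iodo-7-methoxy-2-(2-phenylethyl)-4H-chromen-4-one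
Product: 23 (5S,6R,7S,8S)-5,6,7-tris(benzyloxy)-8-{[7-methoxy-4-oxo-2-(2-phenylethyl)-4H-chromen-6-yl]oxy}-2-(2-phenylethyl)-5,6,7,8-tetrahydro-4H-chromen-4-one
Conditions: 22 (3 equiv), CuI (20 mol %), 3,4,7,8-tetramethyl-1,10-phenanthroline (40 mol %), Cs2CO3, 4 Å MS, toluene, Ar, 90 °C
Reagents that add atoms: none
Why: Ullmann-type copper-catalysed C–O coupling of an aryl iodide with a secondary alcohol forms the aryl–oxygen bond without touching the C8–O bond, so C8 keeps its configuration, and it is placed here because the substrate no longer has an α-ketol or enolisable ketone that copper and base could oxidise or isomerise.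

Step 15
Reactants: 23 tri-O-benzyl ether of the target
Product: 24 (5S,6R,7S,8S)-5,6,7-trihydroxy-8-{[7-methoxy-4-oxo-2-(2-phenylethyl)-4H-chromen-6-yl]oxy}-2-(2-phenylethyl)-5,6,7,8-tetrahydro-4H-chromen-4-one (CNP0125425.2)
Conditions: BCl3 (1 M in CH2Cl2, 10 equiv), pentamethylbenzene (10 equiv), CH2Cl2, −78 °C; then MeOH, −78 °C to rt
Reagents that add atoms: none
Why: Lewis-acid debenzylation with BCl3 at low temperature, pentamethylbenzene trapping the benzyl cations, should cleave the three alkyl benzyl ethers while sparing the aryl methyl ether, both pyranone double bonds and the C8–O–aryl link (a C8 cation would sit next to the electron-poor C8a), which hydrogenolysis might not.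

Compound list
1 | methyl β-D-xylopyranoside | CO[C@@H]1OC[C@@H](O)[C@H](O)[C@H]1O | starting material
2 | methyl 2,3,4-tri-O-benzyl-β-D-xylopyranoside | CO[C@@H]1OC[C@@H](OCc2ccccc2)[C@H](OCc2ccccc2)[C@H]1OCc1ccccc1 | intermediate
3 | 2,3,4-tri-O-benzyl-D-xylopyranose (anomeric mixture) | OC1OC[C@@H](OCc2ccccc2)[C@H](OCc2ccccc2)[C@H]1OCc1ccccc1 | intermediate
4 | 3,4,5-tri-O-benzyl-1,2-dideoxy-D-xylo-hex-1-enitol | C=C[C@H](OCc1ccccc1)[C@@H](OCc1ccccc1)[C@H](OCc1ccccc1)CO | intermediate
5 | 1-C,6-O-bis(9-borabicyclo[3.3.1]nonan-9-yl) adduct of 3,4,5-tri-O-benzyl-2-deoxy-D-xylo-hexitol | B1(CC[C@H](OCc3ccccc3)[C@@H](OCc3ccccc3)[C@H](OCc3ccccc3)COB3C4CCCC3CCC4)C2CCCC1CCC2 | intermediate (not isolated)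
6 | 3,4,5-tri-O-benzyl-2-deoxy-D-xylo-hexitol | OCC[C@H](OCc1ccccc1)[C@@H](OCc1ccccc1)[C@H](OCc1ccccc1)CO | intermediate
7 | 3,4,5-tri-O-benzyl-2-deoxy-D-xylo-hexodialdose | O=CC[C@H](OCc1ccccc1)[C@@H](OCc1ccccc1)[C@H](OCc1ccccc1)C=O | intermediate (key-step precursor)
8 | (2S,3R,4R,5S)-3,4,5-tris(benzyloxy)-2-hydroxycyclohexan-1-one | O[C@@H]1C(=O)C[C@H](OCc2ccccc2)[C@@H](OCc2ccccc2)[C@@H]1OCc1ccccc1 | intermediate (key-step product)
9 | (2S,3S,4R,5S)-3,4,5-tris(benzyloxy)-2-[(triethylsilyl)oxy]cyclohexan-1-one | CC[Si](CC)(CC)O[C@@H]1C(=O)C[C@H](OCc2ccccc2)[C@@H](OCc2ccccc2)[C@@H]1OCc1ccccc1 | intermediate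
10 | 4-phenyl-1-butyne | C#CCCc1ccccc1 | starting material
11 | lithium 4-phenylbut-1-yn-1-ide | [Li]C#CCCc1ccccc1 | intermediate (not isolated)
12 | 5-phenylpent-2-ynal | O=CC#CCCc1ccccc1 | intermediate
13 | lithium enolate of 9 (C1–OLi, C1=C6) | CC[Si](CC)(CC)O[C@@H]1C(O[Li])=C[C@H](OCc2ccccc2)[C@@H](OCc2ccccc2)[C@@H]1OCc1ccccc1 | intermediate (not isolated)
14 | (2S,3S,4R,5S)-3,4,5-tris(benzyloxy)-6-(1-hydroxy-5-phenylpent-2-yn-1-yl)-2-[(triethylsilyl)oxy]cyclohexan-1-one, mixture at C6 and the carbinol carbon | CC[Si](CC)(CC)O[C@@H]1C(=O)C(C(O)C#CCCc2ccccc2)[C@H](OCc2ccccc2)[C@@H](OCc2ccccc2)[C@@H]1OCc1ccccc1 | intermediate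
15 | 3,4,5-tris(benzyloxy)-6-(5-phenylpent-2-ynoyl)-2-[(triethylsilyl)oxy]cyclohexan-1-one, drawn as the C1 enol | CC[Si](CC)(CC)O[C@@H]1C(O)=C(C(=O)C#CCCc2ccccc2)[C@H](OCc2ccccc2)[C@@H](OCc2ccccc2)[C@@H]1OCc1ccccc1 | intermediate
16 | (5S,6R,7S,8S)-5,6,7-tris(benzyloxy)-2-(2-phenylethyl)-8-[(triethylsilyl)oxy]-5,6,7,8-tetrahydro-4H-chromen-4-one | CC[Si](CC)(CC)O[C@@H]1c2oc(CCc3ccccc3)cc(=O)c2[C@H](OCc2ccccc2)[C@@H](OCc2ccccc2)[C@@H]1OCc1ccccc1 | intermediate (not isolated)
17 | (5S,6R,7R,8S)-5,6,7-tris(benzyloxy)-8-hydroxy-2-(2-phenylethyl)-5,6,7,8-tetrahydro-4H-chromen-4-one | O[C@@H]1c2oc(CCc3ccccc3)cc(=O)c2[C@H](OCc2ccccc2)[C@@H](OCc2ccccc2)[C@@H]1OCc1ccccc1 | intermediate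
18 | paeonol (2-hydroxy-4-methoxyacetophenone) | CC(=O)c1ccc(OC)cc1O | starting material
19 | 1-(2-hydroxy-5-iodo-4-methoxyphenyl)ethan-1-one | CC(=O)c1cc(I)c(OC)cc1O | intermediate
20 | ethyl 3-phenylpropanoate | CCOC(=O)CCc1ccccc1 | starting material
21 | 1-(2-hydroxy-5-iodo-4-methoxyphenyl)-5-phenylpentane-1,3-dione | O=C(CC(=O)CCc1ccccc1)c1cc(I)c(OC)cc1O | intermediate (not isolated)
22 | 6-iodo-7-methoxy-2-(2-phenylethyl)-4H-chromen-4-one | COc1cc2oc(CCc3ccccc3)cc(=O)c2cc1I | intermediate
23 | (5S,6R,7S,8S)-5,6,7-tris(benzyloxy)-8-{[7-methoxy-4-oxo-2-(2-phenylethyl)-4H-chromen-6-yl]oxy}-2-(2-phenylethyl)-5,6,7,8-tetrahydro-4H-chromen-4-one | COc1cc2oc(CCc3ccccc3)cc(=O)c2cc1O[C@@H]1c2oc(CCc3ccccc3)cc(=O)c2[C@H](OCc2ccccc2)[C@@H](OCc2ccccc2)[C@@H]1OCc1ccccc1 | intermediate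
24 | (5S,6R,7S,8S)-5,6,7-trihydroxy-8-{[7-methoxy-4-oxo-2-(2-phenylethyl)-4H-chromen-6-yl]oxy}-2-(2-phenylethyl)-5,6,7,8-tetrahydro-4H-chromen-4-one | COc1cc2oc(CCc3ccccc3)cc(=O)c2cc1O[C@@H]1c2oc(CCc3ccccc3)cc(=O)c2[C@H](O)[C@@H](O)[C@@H]1O | target

Total step count: 15. Longest linear sequence: 12 steps (steps 1–7, 9–11, 14, 15).

Steps most likely to fail

Step 6. What may go wrong: the amine base enolises the CH2–CHO terminus faster than the carbene engages it (five-membered aldol closure, E1cB loss of the C5 benzyloxy group), or the facial bias at C8 is too small. Fallback: the same C8–C8a bond is made reductively and without base, and C8 is then corrected by SN2 inversion. From 7, pinacol cyclisation with SmI2 (t-BuOH, THF, −78 °C), which on carbohydrate-derived dialdehydes is expected to give the cis-diol anti to the neighbouring alkoxy group, should give 3,4,5-tris(benzyloxy)cyclohexane-1,2-diol with both hydroxyls trans to the C7 benzyloxy group F1. Its dibutylstannylene acetal F2 (Bu2SnO, MeOH, reflux; not isolated) is cleaved with NBS in CHCl3, which oxidises the axial C8a carbinol and should leave the C8 epimer of the acyloin F3. Mitsunobu reaction with chloroacetic acid (PPh3, DIAD, toluene, 0 °C) inverts C8 to the chloroacetate of the acyloin F4, and thiourea with NaHCO3 in EtOH removes the ester under near-neutral conditions. The route is rejoined at 8.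

Step 14. What may go wrong: the hindered, pseudo-axial C8 alkoxide fails to engage the ortho-substituted aryl–copper species before base and heat degrade the tetrahydrochromone (vinylogous E1cB loss of the C7 benzyloxy group, aromatisation). Fallback: net retention by two SN2 inversions at or below room temperature. From 17, Mitsunobu reaction with 4-nitrobenzoic acid (PPh3, DIAD, THF) gives the inverted 4-nitrobenzoate F5, and K2CO3 in MeOH at 0 °C frees the C8-epimeric alcohol F6. From 22, Miyaura borylation (B2pin2, PdCl2(dppf), KOAc, dioxane, 85 °C) gives the pinacol boronate F7, and NaBO3·4H2O in THF/H2O oxidises it to 6-hydroxy-7-methoxy-2-(2-phenylethyl)-4H-chromen-4-one F8. A second Mitsunobu reaction of F6 with F8 (PPh3, DIAD, toluene) forms the ether with inversion and rejoins the route at 23.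

Step 9. What may go wrong: the lithium enolate expels the C5 benzyloxy group (E1cB) or equilibrates towards C2 before it meets the aldehyde, or the lithium aldolate reverts. Fallback: the enolate is trapped as it forms and the C–C bond is made under Lewis acid, with no basic enolate present. From 9, LiN(SiMe3)2 added to a mixture of 9 and Me3SiCl in THF at −78 °C gives the trimethylsilyl enol ether F9, which adds to 12 in a Mukaiyama aldol reaction (BF3·OEt2, CH2Cl2, −78 °C). The route is rejoined at 14.

Further compounds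
F1 | step 6 | 3,4,5-tris(benzyloxy)cyclohexane-1,2-diol, 1,2-cis-diol trans to the adjacent benzyloxy group | O[C@H]1[C@@H](O)C[C@H](OCc2ccccc2)[C@@H](OCc2ccccc2)[C@@H]1OCc1ccccc1
F2 | step 6 | O,O-dibutylstannylene acetal of F1 | CCCC[Sn]1(CCCC)O[C@H]2[C@@H](O1)C[C@H](OCc3ccccc3)[C@@H](OCc3ccccc3)[C@@H]2OCc2ccccc2
F3 | step 6 | (2R,3R,4R,5S)-3,4,5-tris(benzyloxy)-2-hydroxycyclohexan-1-one (C2 epimer of 8) | O[C@H]1C(=O)C[C@H](OCc2ccccc2)[C@@H](OCc2ccccc2)[C@@H]1OCc1ccccc1
F4 | step 6 | O-chloroacetyl derivative of 8 | ClCC(=O)O[C@@H]1C(=O)C[C@H](OCc2ccccc2)[C@@H](OCc2ccccc2)[C@@H]1OCc1ccccc1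
F5 | step 14 | 4-nitrobenzoate of the C8 epimer of 17 | O=C(O[C@H]1c2oc(CCc3ccccc3)cc(=O)c2[C@H](OCc2ccccc2)[C@@H](OCc2ccccc2)[C@@H]1OCc1ccccc1)c1ccc(cc1)[N+](=O)[O-]
F6 | step 14 | (5S,6R,7R,8R)-5,6,7-tris(benzyloxy)-8-hydroxy-2-(2-phenylethyl)-5,6,7,8-tetrahydro-4H-chromen-4-one (C8 epimer of 17) | O[C@H]1c2oc(CCc3ccccc3)cc(=O)c2[C@H](OCc2ccccc2)[C@@H](OCc2ccccc2)[C@@H]1OCc1ccccc1
F7 | step 14 | 7-methoxy-2-(2-phenylethyl)-6-(4,4,5,5-tetramethyl-1,3,2-dioxaborolan-2-yl)-4H-chromen-4-one | COc1cc2oc(CCc3ccccc3)cc(=O)c2cc1B1OC(C)(C)C(C)(C)O1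
F8 | step 14 | 6-hydroxy-7-methoxy-2-(2-phenylethyl)-4H-chromen-4-one | COc1cc2oc(CCc3ccccc3)cc(=O)c2cc1O
F9 | step 9 | trimethylsilyl enol ether of 9 (C1–OSiMe3, C1=C6) | CC[Si](CC)(CC)O[C@@H]1C(O[Si](C)(C)C)=C[C@H](OCc2ccccc2)[C@@H](OCc2ccccc2)[C@@H]1OCc1ccccc1
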